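## Retrosynthetic overview

- Numbering follows the chain C2(Me2)–C3(OAc)–…–C22(=O)–C23(Me2). Ring A is the oxepane O/C2–C7, ring B the cyclohexane C6–C11, ring C the cyclohexane C14–C19, ring D the oxepane O/C18–C23.
- Feature: in ring B the quaternary C6 (CH3 and C5) lies between C7–O and C11, so C6 is the β-carbon of a 4-silyloxy-3-methylcyclohex-2-enone with C10 as carbonyl and C11 as enolate carbon. C19 of ring C repeats the pattern with C18–O and C14.
- Key disconnection (C5–C6 and C11–C12): homoprenyl copper addition to enone 7 anti to the C7 silyloxy group, trapping of the enolate at C11 by the ring C/D aldehyde 27 (C12), and dehydration to enone 31.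
- Aldehyde 27 goes back to the same conjugate adduct, isolated as silyl enol ether 10 and converted into enol triflate 12. Ring D is closed by 7-endo epoxide opening, the carbonyl is transposed from C15 to C14 with entry of the C15 methyl, and C14=CH2, epoxide, vinyl opening and ozonolysis follow.
- Ring order: rings B and C come from the carbocycle of 3-methylanisole, ring D closes in step 11 and ring A in step 24. C11 (hydrogenation), C10=CH2 and C22=O follow.

Key step: step 21

Remark on the chemistry: the D-fructose-derived Shi ketone is assumed to give the (R)-epoxide from an R–CH=C(CH3)2 terminus (as 3R requires), and the lipase is assumed to acylate the (R)-enantiomer of 5 faster.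

## Route

Step 1
Reactants: 1 3-methylanisole
Product: 2 1-methoxy-5-methylcyclohexa-1,4-diene
Conditions: Li, NH3 (l), t-BuOH, THF, −78 → −33 °C
Reagents that add atoms: none
Why: Birch reduction of the anisole leaves the methoxy- and methyl-bearing carbons olefinic and so should give the unconjugated 1,4-diene.

Step 2
Reactants: 2 1-methoxy-5-methylcyclohexa-1,4-diene
Product: 3 3-methylcyclohex-3-en-1-one
Conditions: oxalic acid (cat), MeOH/H2O, rt
Reagents that add atoms: water, O
Why: Mild acid hydrolysis of the enol ether should release the ketone without moving the trisubstituted alkene into conjugation.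

Step 3
Reactants: 3 3-methylcyclohex-3-en-1-one
Product: 5 rac-4-hydroxy-3-methylcyclohex-2-en-1-one, via epoxy ketone 4 (not isolated)
Conditions: mCPBA, CH2Cl2, 0 °C; then Et3N, rt
Reagents that add atoms: mCPBA (3-chloroperbenzoic acid), O=C(OO)c1cccc(Cl)c1
Why: Prilezhaev epoxidation of the electron-rich alkene followed by amine-induced E1cB opening of the β,γ-epoxy ketone should give the γ-hydroxy enone.

Step 4
Reactants: 5 rac-4-hydroxy-3-methylcyclohex-2-en-1-one
Product: 6 (S)-4-hydroxy-3-methylcyclohex-2-en-1-one
Conditions: lipase PS (Burkholderia cepacia), vinyl acetate, t-BuOMe, rt, run to just past half conversion; chromatographic separation from the (R)-acetate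
Reagents that add atoms: none
Why: Lipase-catalysed kinetic resolution by enantioselective transesterification should acylate the (R)-alcohol faster, so that the (S)-alcohol is recovered and the C7/C18 configuration of the target is fixed here.

Step 5
Reactants: 6 (S)-4-hydroxy-3-methylcyclohex-2-en-1-one
Product: 7 (S)-3-methyl-4-(triethylsilyloxy)cyclohex-2-en-1-one
Conditions: Et3SiCl, imidazole, CH2Cl2, 0 °C → rt
Reagents that add atoms: chlorotriethylsilane, CC[Si](Cl)(CC)CC
Why: Imidazole-mediated silylation gives a triethylsilyl ether that is bulky enough to direct the copper additions and labile enough to be removed later beside a tertiary triethylsilyl ether and a TBS ether.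

Step 6
Reactants: 8 5-bromo-2-methylpent-2-ene
Product: 9 (4-methylpent-3-en-1-yl)magnesium bromide
Conditions: Mg, I2 (cat), THF, rt → 40 °C
Reagents that add atoms: magnesium, [Mg]
Why: Insertion of magnesium into the primary C–Br bond should give the homoallylic Grignard reagent, which is used as a titrated solution in steps 7 and 21.

Step 7
Reactants: 7 (S)-3-methyl-4-(triethylsilyloxy)cyclohex-2-en-1-one; 9 (4-methylpent-3-en-1-yl)magnesium bromide
Product: 10 trimethylsilyl enol ether of the homoprenyl adduct (C15–OSiMe3, C14=C15)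
Conditions: CuBr·SMe2 (10 mol%), Me3SiCl, HMPA, THF, −78 → −40 °C; Et3N, then cold aq NaHCO3, pentane; filtration through Et3N-deactivated silica
Reagents that add atoms: chlorotrimethylsilane, C[Si](C)(C)Cl
Why: Copper-catalysed 1,4-addition of the Grignard reagent accelerated by Me3SiCl should occur anti to the adjacent silyloxy group (the same control as in step 21), which sets the quaternary C19 with its methyl cis and C20 trans to the C18 oxygen, and silylation on oxygen as the adduct forms should fix the double bond between C14 and C15 in an isolable, regiodefined silyl enol ether.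

Step 8
Reactants: 10 trimethylsilyl enol ether of the homoprenyl adduct
Product: 12 enol triflate of the homoprenyl adduct (C15–OTf), via lithium enolate 11 (not isolated)
Conditions: CH3Li, THF, 0 °C → rt; then Comins' reagent, −78 → 0 °C
Reagents that add atoms: Comins' reagent (N-(5-chloropyridin-2-yl)bis(trifluoromethanesulfonyl)imide), O=S(=O)(N(c1ccc(Cl)cn1)S(=O)(=O)C(F)(F)F)C(F)(F)F
Why: Cleavage of the enol O–Si bond by methyllithium should release the lithium enolate without loss of regiochemistry because no proton source is present, and O-sulfonylation by the N-aryl triflimide then gives the alkenyl triflate, the alkyl triethylsilyl ether being inert to methyllithium under these conditions.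

Step 9
Reactants: 12 enol triflate with C18–OSiEt3
Product: 13 enol triflate with free C18–OH
Conditions: PPTS (cat), MeOH, rt → 40 °C
Reagents that add atoms: none
Why: Acid-catalysed methanolysis should remove the secondary triethylsilyl ether while the enol triflate and the trisubstituted alkene stay inert.

Step 10
Reactants: 13 enol triflate with free C18–OH
Product: 14 (22R)-epoxy alcohol
Conditions: D-fructose-derived Shi ketone (30 mol%), KHSO5 (as 2KHSO5·KHSO4·K2SO4), K2CO3, Bu4NHSO4 (cat), MeCN/CH2(OMe)2/aq Na2B4O7 buffer, 0 °C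
Reagents that add atoms: potassium peroxymonosulfate (KHSO5), [K+].[O-]S(=O)(=O)OO
Why: Shi epoxidation, in which the chiral dioxirane attacks the electron-rich trisubstituted alkene through the spiro transition state, should give the (22R)-epoxide under catalyst control and leave the electron-poor enol triflate alkene alone.

Step 11
Reactants: 14 (22R)-epoxy alcohol
Product: 15 ring C/D enol triflate with C22–OH
Conditions: CSA (10 mol%), CH2Cl2, 0 °C
Reagents that add atoms: none
Why: Acid-catalysed epoxide-opening cyclisation in the 7-endo mode, in which the C18 hydroxyl attacks the tertiary C23 that carries most of the positive charge, should close ring D trans-fused (C18–O and C19–C20 are already trans) and leave the C22–O bond and its configuration intact, the deactivated enol triflate being unable to intercept the cation.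

Step 12
Reactants: 15 ring C/D enol triflate with C22–OH
Product: 16 C22 tert-butyldimethylsilyl ether
Conditions: t-BuMe2SiOTf, 2,6-lutidine, CH2Cl2, −78 → 0 °C
Reagents that add atoms: tert-butyldimethylsilyl triflate, CC(C)(C)[Si](C)(C)OS(=O)(=O)C(F)(F)F
Why: Silylation with the silyl triflate protects the hindered secondary C22 alcohol as a TBS ether that should outlast every step up to step 28 and so masks the future C22 ketone.

Step 13
Reactants: 16 C22 tert-butyldimethylsilyl ether
Product: 17 C14=C15 alkene bearing the C15 methyl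
Conditions: CH3MgBr, Fe(acac)3 (5 mol%), THF/NMP, −20 → 0 °C
Reagents that add atoms: methylmagnesium bromide, C[Mg]Br
Why: Iron-catalysed Kumada-type cross-coupling of the alkenyl triflate with the methyl Grignard reagent should replace the triflate by CH3 without moving the double bond, so the C15 methyl enters on a defined trisubstituted alkene.

Step 14
Reactants: 17 C14=C15 alkene bearing the C15 methyl
Product: 19 C14 alcohol of ring C/D, via alkylborane 18 (not isolated)
Conditions: BH3·THF, THF, 0 °C → rt; then NaOH, H2O2, H2O, 0 °C → rt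
Reagents that add atoms: hydrogen peroxide, OO
Why: Hydroboration–oxidation should place boron on the less substituted C14 from the face opposite the axial C19 methyl and replace it by OH with retention, which moves the oxygen from C15 to C14, and the configurations formed at C14 and C15 are provisional because both are reset in step 15.

Step 15
Reactants: 19 C14 alcohol of ring C/D
Product: 21 ring C/D C14 ketone, via axial-methyl ketone 20 (not isolated)
Conditions: Dess–Martin periodinane, CH2Cl2, rt; then K2CO3 (cat), MeOH, rt on the crude ketone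
Reagents that add atoms: none
Why: Dess–Martin oxidation gives the C14 ketone and base-mediated enolisation should then equilibrate C15 to the equatorial methyl epimer, which avoids the 1,3-diaxial CH3/CH3 contact with the C19 methyl (thermodynamic control of C15).

Step 16
Reactants: 21 ring C/D C14 ketone
Product: 22 C14 exocyclic methylene compound
Conditions: Ph3PCH3Br, KOtBu, toluene, 90 °C
Reagents that add atoms: methyltriphenylphosphonium bromide, C[P+](c1ccccc1)(c1ccccc1)c1ccccc1.[Br-]
Why: Wittig methylenation with excess ylide at elevated temperature should convert the hindered ketone into the exocyclic alkene, and the equatorial C15 methyl is kept because it belongs to the stable epimer of the ketone that is consumed.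

Step 17
Reactants: 22 C14 exocyclic methylene compound
Product: 23 C13–C14 spiro-epoxide
Conditions: dimethyldioxirane, acetone, 0 °C
Reagents that add atoms: dimethyldioxirane, CC1(C)OO1
Why: Electrophilic epoxidation by the dioxirane should take place on the alkene face opposite the axial C19 methyl that flanks it, so the epoxide oxygen ends up axial and trans to that methyl, which sets C14 (a carbon nucleophile adding to ketone 21 would approach from the same face and give the opposite C14 epimer).

Step 18
Reactants: 23 C13–C14 spiro-epoxide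
Product: 24 homoallylic tertiary alcohol
Conditions: CH2=CHMgBr, CuI (10 mol%), THF, −30 → 0 °C
Reagents that add atoms: vinylmagnesium bromide, C=C[Mg]Br
Why: Copper-catalysed SN2 opening of the 2,2-disubstituted epoxide by the vinyl Grignard reagent should occur at the CH2 terminus (C13), so the C14–O bond and the configuration set in step 17 are kept and C12 enters as a vinyl carbon.

Step 19
Reactants: 24 homoallylic tertiary alcohol
Product: 25 C14 triethylsilyl ether
Conditions: Et3SiOTf, 2,6-lutidine, CH2Cl2, 0 °C → rt
Reagents that add atoms: triethylsilyl triflate, CC[Si](CC)(CC)OS(=O)(=O)C(F)(F)F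
Why: The reactive silyl triflate should silylate the hindered tertiary C14 alcohol, which must be masked before the aldehyde meets a basic enolate.

Step 20
Reactants: 25 C14 triethylsilyl ether
Product: 27 ring C/D C12 aldehyde, via ozonide 26 (not isolated)
Conditions: O3, CH2Cl2, −78 °C; then PPh3, −78 °C → rt; used without chromatography
Reagents that add atoms: ozone, [O-][O+]=O
Why: Ozonolysis with reductive work-up should cleave the terminal alkene to the C12 aldehyde and leave the silyl ethers and the oxepane untouched.

Step 21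
Reactants: 7 (S)-3-methyl-4-(triethylsilyloxy)cyclohex-2-en-1-one; 9 (4-methylpent-3-en-1-yl)magnesium bromide; 27 ring C/D C12 aldehyde
Product: 31 C11=C12 enone, via magnesium enolate 28 (not isolated), via magnesium aldolate 29 (not isolated), via mesylate 30 (not isolated)
Conditions: 7 and 9 (slight excess of 7 over 9, both in excess over 27), CuBr·SMe2 (20 mol%), THF, −40 → −20 °C; then 27, −78 °C; then CH3SO2Cl, −78 → 0 °C; then DBU, 0 °C → rt
Reagents that add atoms: none
Why: Transmetalation of 9 to a homoprenylcopper species, π-complexation with enone 7 and reductive elimination should deliver the homoprenyl group to C6 on the face opposite the pseudoaxial C7 silyloxy group, which forms the C5–C6 bond, the quaternary centre C6 (methyl cis and C5 trans to the C7 oxygen) and the regiodefined bromomagnesium enolate 28. In the absence of proton sources the enolate cannot equilibrate towards C9, so it should add through C11 to the aldehyde carbon C12 of 27 in a closed six-membered aldol transition state, forming the C11–C12 bond; the configurations at C11 and C12 of aldolate 29 do not matter. Mesylation of the aldolate in the same flask to 30 and E1cB elimination with DBU should give the exocyclic enone 31, expected as the Z isomer in which C13 points away from the quaternary C6, a geometry that is erased in step 26. The closest known reaction type is the three-component coupling of 4-silyloxy cycloalkenones by copper-mediated conjugate addition and aldol trapping of the enolate, followed by dehydration of the aldol. No ring is closed, and the only new stereocentre, C6, is controlled by the C7 silyloxy substituent on the neighbouring carbon. The step needs anti facial selectivity (secured by C7–OSiEt3), reaction at C11 and not C9 (secured by forming the enolate through conjugate addition) and addition to the aldehyde in preference to proton transfer from C13 (favoured by low temperature and the magnesium counter-ion).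

Step 22
Reactants: 31 C11=C12 enone
Product: 32 enone with free C7–OH
Conditions: PPTS (cat), MeOH/CH2Cl2, 0 °C → rt
Reagents that add atoms: none
Why: Acid-catalysed methanolysis should cleave the secondary C7 triethylsilyl ether much faster than the tertiary, doubly α-branched C14 triethylsilyl ether and the TBS ether, and loss of the C14 group would in any case not block the following steps.

Step 23
Reactants: 32 enone with free C7–OH
Product: 33 (3R)-epoxy alcohol
Conditions: D-fructose-derived Shi ketone (30 mol%), KHSO5 (as 2KHSO5·KHSO4·K2SO4), K2CO3, Bu4NHSO4 (cat), MeCN/CH2(OMe)2/aq Na2B4O7 buffer, 0 °C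
Reagents that add atoms: potassium peroxymonosulfate (KHSO5), [K+].[O-]S(=O)(=O)OO
Why: Shi epoxidation as in step 10, in which the electrophilic chiral dioxirane selects the trisubstituted alkene over the electron-poor enone alkene, should give the (3R)-epoxide under catalyst control.

Step 24
Reactants: 33 (3R)-epoxy alcohol
Product: 34 ring A/B enone with C3–OH
Conditions: CSA (10 mol%), CH2Cl2, 0 °C
Reagents that add atoms: none
Why: Acid-catalysed 7-endo epoxide opening, in which the C7 hydroxyl attacks the tertiary C2 of the protonated epoxide, should close ring A trans-fused (C7–O and C6–C5 are already trans) and leave the C3–O bond intact, so C3 keeps the R configuration set in step 23.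

Step 25
Reactants: 34 ring A/B enone with C3–OH
Product: 35 C3 acetate
Conditions: Ac2O, pyridine, DMAP (cat), CH2Cl2, 0 °C → rt
Reagents that add atoms: acetic anhydride, CC(=O)OC(C)=O
Why: DMAP-catalysed acylation should esterify the only free hydroxyl (C3) with retention.

Step 26
Reactants: 35 C3 acetate
Product: 36 saturated C10 ketone
Conditions: H2 (1 atm), Pd/C, EtOAc, rt
Reagents that add atoms: none
Why: Heterogeneous hydrogenation should add H2 to the conjugated C11=C12 bond from the face opposite the axial C6 methyl of the now rigid trans-fused A/B system, which places the C11 hydrogen axial and the C12 chain equatorial (cis to the C6 methyl) as in the target; this is also the thermodynamic arrangement at the epimerisable C11, and silyl ethers, acetate and ketone are stable in ethyl acetate.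

Step 27
Reactants: 36 saturated C10 ketone
Product: 37 C10 exocyclic methylene compound
Conditions: Zn, CH2Br2, TiCl4, THF/CH2Cl2, 0 °C → rt
Reagents that add atoms: dibromomethane, BrCBr
Why: Takai–Lombardo methylenation with the non-basic geminal dimetallic methylene reagent should olefinate the hindered ketone without epimerising C11 and without attacking the acetate.

Step 28
Reactants: 37 C10 exocyclic methylene compound
Product: 38 C14,C22 diol
Conditions: HF·pyridine, pyridine, THF, 0 °C → rt
Reagents that add atoms: none
Why: Fluoride-driven cleavage (strong Si–F bond) should remove both silyl ethers under buffered conditions that spare the acetate and the exocyclic alkene.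

Step 29
Reactants: 38 C14,C22 diol
Product: 39 target
Conditions: Dess–Martin periodinane, CH2Cl2, 0 °C → rt
Reagents that add atoms: none
Why: Dess–Martin oxidation should convert the only secondary alcohol (C22) into the ketone, the tertiary C14 alcohol being inert.

## Compound list

1 | 3-methylanisole | COc1cccc(C)c1 | starting material
2 | 1-methoxy-5-methylcyclohexa-1,4-diene | COC1=CCC=C(C)C1 | intermediate
3 | 3-methylcyclohex-3-en-1-one | CC1=CCCC(=O)C1 | intermediate
4 | rac-1-methyl-7-oxabicyclo[4.1.0]heptan-3-one (3,4-epoxy-3-methylcyclohexanone) | CC12CC(=O)CCC1O2 | intermediate (not isolated)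
5 | rac-4-hydroxy-3-methylcyclohex-2-en-1-one | CC1=CC(=O)CCC1O | intermediate
6 | (S)-4-hydroxy-3-methylcyclohex-2-en-1-one | O=C1CC[C@H](O)C(C)=C1 | intermediate
7 | (S)-3-methyl-4-(triethylsilyloxy)cyclohex-2-en-1-one | O=C1CC[C@H](O[Si](CC)(CC)CC)C(C)=C1 | intermediate
8 | 5-bromo-2-methylpent-2-ene | CC(C)=CCCBr | starting material
9 | (4-methylpent-3-en-1-yl)magnesium bromide | CC(C)=CCC[Mg]Br | intermediate
10 | trimethyl{[(3S,4S)-3-methyl-3-(4-methylpent-3-en-1-yl)-4-(triethylsilyloxy)cyclohex-1-en-1-yl]oxy}silane (homoprenyl trans to OSiEt3) | C[Si](C)(C)OC1=C[C@](C)(CCC=C(C)C)[C@@H](O[Si](CC)(CC)CC)CC1 | intermediate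
11 | lithium enolate from 10 (C=C towards the former enone α-carbon) | [Li]OC1=C[C@](C)(CCC=C(C)C)[C@@H](O[Si](CC)(CC)CC)CC1 | intermediate (not isolated)
12 | (3S,4S)-3-methyl-3-(4-methylpent-3-en-1-yl)-4-(triethylsilyloxy)cyclohex-1-en-1-yl trifluoromethanesulfonate | O=S(=O)(OC1=C[C@](C)(CCC=C(C)C)[C@@H](O[Si](CC)(CC)CC)CC1)C(F)(F)F | intermediate
13 | (3S,4S)-4-hydroxy-3-methyl-3-(4-methylpent-3-en-1-yl)cyclohex-1-en-1-yl trifluoromethanesulfonate | O=S(=O)(OC1=C[C@](C)(CCC=C(C)C)[C@@H](O)CC1)C(F)(F)F | intermediate
14 | (3S,4S)-3-{2-[(2R)-3,3-dimethyloxiran-2-yl]ethyl}-4-hydroxy-3-methylcyclohex-1-en-1-yl trifluoromethanesulfonate | O=S(=O)(OC1=C[C@](C)(CC[C@H]2OC2(C)C)[C@@H](O)CC1)C(F)(F)F | intermediate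
15 | ring C/D enol triflate: trans-fused 3-hydroxy-2,2,5a-trimethyl-2,3,4,5,5a,8,9,9a-octahydro-1-benzoxepin-6-yl triflate, (22R), C19 methyl and C18–H trans | O=S(=O)(OC1=C[C@]2(C)CC[C@@H](O)C(C)(C)O[C@H]2CC1)C(F)(F)F | intermediate
16 | C22 tert-butyldimethylsilyl ether of 15 | O=S(=O)(OC1=C[C@]2(C)CC[C@@H](O[Si](C)(C)C(C)(C)C)C(C)(C)O[C@H]2CC1)C(F)(F)F | intermediate
17 | trans-fused 3-(tert-butyldimethylsilyloxy)-2,2,5a,7-tetramethyl-2,3,4,5,5a,8,9,9a-octahydro-1-benzoxepine (C14=C15 alkene) | CC1=C[C@]2(C)CC[C@@H](O[Si](C)(C)C(C)(C)C)C(C)(C)O[C@H]2CC1 | intermediate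
18 | C14 monoalkylborane from 17 (boron and C15–H on the face opposite the C19 methyl) | B[C@H]1[C@H](C)CC[C@@H]2OC(C)(C)[C@H](O[Si](C)(C)C(C)(C)C)CC[C@]21C | intermediate (not isolated)
19 | C14 alcohol (OH trans to the C19 methyl, C15 methyl cis to it, as expected from step 14) | O[C@H]1[C@H](C)CC[C@@H]2OC(C)(C)[C@H](O[Si](C)(C)C(C)(C)C)CC[C@]21C | intermediate
20 | C14 ketone with axial C15 methyl (cis to the C19 methyl) | O=C1[C@H](C)CC[C@@H]2OC(C)(C)[C@H](O[Si](C)(C)C(C)(C)C)CC[C@]21C | intermediate (not isolated)
21 | ring C/D C14 ketone: trans-fused 3-(tert-butyldimethylsilyloxy)-2,2,5a,7-tetramethyloctahydro-1-benzoxepin-6-one, C15 methyl equatorial (trans to the C19 methyl) | O=C1[C@@H](C)CC[C@@H]2OC(C)(C)[C@H](O[Si](C)(C)C(C)(C)C)CC[C@]21C | intermediate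
22 | C14 exocyclic methylene analogue of 21 | C=C1[C@@H](C)CC[C@@H]2OC(C)(C)[C@H](O[Si](C)(C)C(C)(C)C)CC[C@]21C | intermediate
23 | C13–C14 spiro-epoxide (epoxide O trans to the C19 methyl) | C1O[C@]12[C@@H](C)CC[C@@H]3OC(C)(C)[C@H](O[Si](C)(C)C(C)(C)C)CC[C@]32C | intermediate
24 | C14 allyl carbinol (OH trans, allyl cis to the C19 methyl) | C=CC[C@]1(O)[C@@H](C)CC[C@@H]2OC(C)(C)[C@H](O[Si](C)(C)C(C)(C)C)CC[C@]21C | intermediate
25 | C14 triethylsilyl ether of 24 | C=CC[C@]1(O[Si](CC)(CC)CC)[C@@H](C)CC[C@@H]2OC(C)(C)[C@H](O[Si](C)(C)C(C)(C)C)CC[C@]21C | intermediate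
26 | ozonide (1,2,4-trioxolane) of 25 | C1OC(C[C@]2(O[Si](CC)(CC)CC)[C@@H](C)CC[C@@H]3OC(C)(C)[C@H](O[Si](C)(C)C(C)(C)C)CC[C@]32C)OO1 | intermediate (not isolated)
27 | ring C/D C12 aldehyde (C14 OSiEt3, C22 OTBS) | O=CC[C@]1(O[Si](CC)(CC)CC)[C@@H](C)CC[C@@H]2OC(C)(C)[C@H](O[Si](C)(C)C(C)(C)C)CC[C@]21C | intermediate
28 | bromomagnesium enolate from homoprenyl addition to 7 (homoprenyl trans to OSiEt3, C=C towards the former enone α-carbon) | Br[Mg]OC1=C[C@](C)(CCC=C(C)C)[C@@H](O[Si](CC)(CC)CC)CC1 | intermediate (not isolated)
29 | bromomagnesium aldolate (C11/C12 diastereomer mixture) | O=C1CC[C@H](O[Si](CC)(CC)CC)[C@@](C)(CCC=C(C)C)C1C(O[Mg]Br)C[C@]1(O[Si](CC)(CC)CC)[C@@H](C)CC[C@@H]2OC(C)(C)[C@H](O[Si](C)(C)C(C)(C)C)CC[C@]21C | intermediate (not isolated)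
30 | C12 mesylate of the aldol (C11/C12 diastereomer mixture) | O=C1CC[C@H](O[Si](CC)(CC)CC)[C@@](C)(CCC=C(C)C)C1C(OS(C)(=O)=O)C[C@]1(O[Si](CC)(CC)CC)[C@@H](C)CC[C@@H]2OC(C)(C)[C@H](O[Si](C)(C)C(C)(C)C)CC[C@]21C | intermediate (not isolated)
31 | coupled (Z)-C11=C12 enone (C7 OSiEt3, C14 OSiEt3, C22 OTBS; homoprenyl trans to C7–O) | O=C1CC[C@H](O[Si](CC)(CC)CC)[C@@](C)(CCC=C(C)C)/C1=C/C[C@]1(O[Si](CC)(CC)CC)[C@@H](C)CC[C@@H]2OC(C)(C)[C@H](O[Si](C)(C)C(C)(C)C)CC[C@]21C | intermediate
32 | enone with free C7–OH | O=C1CC[C@H](O)[C@@](C)(CCC=C(C)C)/C1=C/C[C@]1(O[Si](CC)(CC)CC)[C@@H](C)CC[C@@H]2OC(C)(C)[C@H](O[Si](C)(C)C(C)(C)C)CC[C@]21C | intermediate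
33 | (3R)-2,3-epoxide of 32 | O=C1CC[C@H](O)[C@@](C)(CC[C@H]2OC2(C)C)/C1=C/C[C@]1(O[Si](CC)(CC)CC)[C@@H](C)CC[C@@H]2OC(C)(C)[C@H](O[Si](C)(C)C(C)(C)C)CC[C@]21C | intermediate
34 | ring A/B enone with trans-fused oxepane and (3R)-OH | O=C1CC[C@@H]2OC(C)(C)[C@H](O)CC[C@@]2(C)/C1=C/C[C@]1(O[Si](CC)(CC)CC)[C@@H](C)CC[C@@H]2OC(C)(C)[C@H](O[Si](C)(C)C(C)(C)C)CC[C@]21C | intermediate
35 | C3 acetate of 34 | O=C1CC[C@@H]2OC(C)(C)[C@H](OC(C)=O)CC[C@@]2(C)/C1=C/C[C@]1(O[Si](CC)(CC)CC)[C@@H](C)CC[C@@H]2OC(C)(C)[C@H](O[Si](C)(C)C(C)(C)C)CC[C@]21C | intermediate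
36 | saturated C10 ketone (C11–H trans to the C6 methyl, side chain equatorial) | O=C1CC[C@@H]2OC(C)(C)[C@H](OC(C)=O)CC[C@@]2(C)[C@@H]1CC[C@]1(O[Si](CC)(CC)CC)[C@@H](C)CC[C@@H]2OC(C)(C)[C@H](O[Si](C)(C)C(C)(C)C)CC[C@]21C | intermediate
37 | C10 exocyclic methylene compound (C14 OSiEt3, C22 OTBS) | C=C1CC[C@@H]2OC(C)(C)[C@H](OC(C)=O)CC[C@@]2(C)[C@@H]1CC[C@]1(O[Si](CC)(CC)CC)[C@@H](C)CC[C@@H]2OC(C)(C)[C@H](O[Si](C)(C)C(C)(C)C)CC[C@]21C | intermediate
38 | C14,C22 diol | C=C1CC[C@@H]2OC(C)(C)[C@H](OC(C)=O)CC[C@@]2(C)[C@@H]1CC[C@]1(O)[C@@H](C)CC[C@@H]2OC(C)(C)[C@H](O)CC[C@]21C | intermediate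
39 | target | C=C1CC[C@@H]2OC(C)(C)[C@H](OC(C)=O)CC[C@@]2(C)[C@@H]1CC[C@]1(O)[C@@H](C)CC[C@@H]2OC(C)(C)C(=O)CC[C@]21C | target

## Step count and risks

Total step count: 29. Longest linear sequence: 28 steps (steps 1–5 and 7–29; step 6 prepares the Grignard reagent used in steps 7 and 21).

Steps most likely to fail:

1. Step 21 (key coupling). The hindered magnesium enolate may take a proton from C13 of the neopentyl-type aldehyde, with loss of the C14 silanolate, faster than it adds. The copper-mediated addition to the β,β-disubstituted enone may also be too slow at the temperature that the aldol step tolerates. The fallback splits the coupling and sets out from 10 and 27, the silyl enol ether 10 of step 7 serving as the regiodefined enolate equivalent. A Mukaiyama aldol addition of 10 to 27 (BF3·OEt2, CH2Cl2, −78 °C) should give the β-hydroxy ketone F1 under non-basic conditions. Mesylation (CH3SO2Cl, Et3N) to 30 and elimination with DBU bring the route back at 31.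

2. Step 24 (closure of ring A). Attack of the C7 hydroxyl at the secondary C3 (6-exo, giving a tetrahydropyran with a 2-hydroxyprop-2-yl side chain) or a hydride shift in the opened epoxide may compete with the 7-endo closure. The fallback removes the choice of ring size and sets out from 31. Shi epoxidation of 31 under the conditions of step 23 gives the (3R)-epoxide F2 with the C7 silyl ether still in place. Isomerisation of the epoxide with Me3SiOTf and DBU (toluene, 0 °C) should give the trimethylsilyl ether of the 2-methylallylic alcohol F3 with the C3–O bond untouched. PPTS in MeOH removes the trimethylsilyl group and the C7 triethylsilyl group to give the diol F4. Intramolecular alkoxymercuration with Hg(OCOCF3)2 and K2CO3 in MeCN lets the C7 hydroxyl add to the internal alkene carbon C2 (7-exo, no smaller ring possible) and should give the organomercurial F5. Demercuration with Bu3SnH leaves the second C2 methyl group and returns the route at 34.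

3. Step 18 (opening of the spiro-epoxide). Substitution at the CH2 group next to the fully substituted C14 may be slow, and magnesium salts may instead rearrange the epoxide to an aldehyde by hydride shift. The fallback avoids substitution at this carbon and sets out from 22. Dihydroxylation (OsO4 cat, N-methylmorpholine N-oxide, acetone/H2O) from the face opposite the C19 methyl should give the diol F6 with the C14 oxygen placed as in 23. Oxidation of the primary alcohol (SO3·pyridine, DMSO, i-Pr2NEt) gives the α-hydroxy aldehyde F7, and Et3SiOTf with 2,6-lutidine gives the α-silyloxy aldehyde F8. Wittig homologation with Ph3P=CHOCH3 gives the enol ether F9, and hydrolysis with Hg(OAc)2 in aqueous THF returns the route at 27.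

Further compounds
F1 | step 21 | β-hydroxy ketone (aldol of 10 and 27, C11/C12 diastereomer mixture) | O=C1CC[C@H](O[Si](CC)(CC)CC)[C@@](C)(CCC=C(C)C)C1C(O)C[C@]1(O[Si](CC)(CC)CC)[C@@H](C)CC[C@@H]2OC(C)(C)[C@H](O[Si](C)(C)C(C)(C)C)CC[C@]21C
F2 | step 24 | (3R)-2,3-epoxide of 31 | O=C1CC[C@H](O[Si](CC)(CC)CC)[C@@](C)(CC[C@H]2OC2(C)C)/C1=C/C[C@]1(O[Si](CC)(CC)CC)[C@@H](C)CC[C@@H]2OC(C)(C)[C@H](O[Si](C)(C)C(C)(C)C)CC[C@]21C
F3 | step 24 | (3R)-3-trimethylsilyloxy-2-methylalk-1-ene from F2 | O=C1CC[C@H](O[Si](CC)(CC)CC)[C@@](C)(CC[C@@H](O[Si](C)(C)C)C(C)=C)/C1=C/C[C@]1(O[Si](CC)(CC)CC)[C@@H](C)CC[C@@H]2OC(C)(C)[C@H](O[Si](C)(C)C(C)(C)C)CC[C@]21C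
F4 | step 24 | C3,C7 diol with isopropenyl terminus | O=C1CC[C@H](O)[C@@](C)(CC[C@@H](O)C(C)=C)/C1=C/C[C@]1(O[Si](CC)(CC)CC)[C@@H](C)CC[C@@H]2OC(C)(C)[C@H](O[Si](C)(C)C(C)(C)C)CC[C@]21C
F5 | step 24 | ring A organomercurial (C2 bears CH3 and CH2HgOCOCF3) | O=C1CC[C@@H]2OC(C)(C[Hg]OC(=O)C(F)(F)F)[C@H](O)CC[C@@]2(C)/C1=C/C[C@]1(O[Si](CC)(CC)CC)[C@@H](C)CC[C@@H]2OC(C)(C)[C@H](O[Si](C)(C)C(C)(C)C)CC[C@]21C
F6 | step 18 | C13,C14 diol (C14–OH trans to the C19 methyl) | OC[C@]1(O)[C@@H](C)CC[C@@H]2OC(C)(C)[C@H](O[Si](C)(C)C(C)(C)C)CC[C@]21C
F7 | step 18 | C14 hydroxy C13 aldehyde | O=C[C@]1(O)[C@@H](C)CC[C@@H]2OC(C)(C)[C@H](O[Si](C)(C)C(C)(C)C)CC[C@]21C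
F8 | step 18 | C14 triethylsilyloxy C13 aldehyde | O=C[C@]1(O[Si](CC)(CC)CC)[C@@H](C)CC[C@@H]2OC(C)(C)[C@H](O[Si](C)(C)C(C)(C)C)CC[C@]21C
F9 | step 18 | methyl enol ether (E/Z mixture) | COC=C[C@]1(O[Si](CC)(CC)CC)[C@@H](C)CC[C@@H]2OC(C)(C)[C@H](O[Si](C)(C)C(C)(C)C)CC[C@]21C
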